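The winter run holds 34.7% of its substrate at 2.00 min and 34.6% at 3.00 min, so it stops with substrate unconverted.

| setting | winter | midnight | beta | eta |
|---|---|---|---|---|
| substrate | 39 mM | 39 mM | 39 mM | 39 mM |
| coupling partner | 0.95 equiv | 0.95 equiv | 0.950 equiv | 0.950 equiv |
| free catalyst | 3.3 mol% | 3.3 mol% | 3.3 mol% | 3.3 mol% |
| second catalyst | 6.4 mol% | 6.4 mol% | 6.4 mol% | 6.4 mol% |
| impurity | 2.4 mM | 3 mM | 1.4 mM | 4.2 mM |
| remark | run made earlier | run made earlier |  |  |
| time |  |  | 6.0 min | 6.0 min |

- winter (time / min: substrate / %, target / %, open intermediate / %): 0.250: 37.9, 14.9, 46.4; 0.833: 36.0, 20.6, 41.1; 1.33: 35.6, 21.2, 40.7; 2.00: 34.7, 21.3, 41.0; 3.00: 34.6, 21.8, 41.7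
- midnight (time / min: substrate / %, target / %, open intermediate / %): 0.250: 47.5, 11.7, 37.7; 0.833: 46.0, 18.1, 33.0; 1.33: 46.5, 17.9, 32.9; 2.00: 46.9, 19.3, 33.7; 3.00: 46.0, 19.3, 33.8

(readings scatter by 1 percentage point)



- which of these there is most of at the end, counted by the substrate in it, beta (substrate / target / open intermediate)
- which of these there is most of at the end, counted by the substrate in it, eta (substrate / target / open intermediate)
- the largest of these amounts at the end, in percent of the substrate charged, beta
- the largest of these amounts at the end, in percent of the substrate charged, eta

The midnight run, with more impurity, stops higher, at 46.0%. The working picture is that impurity removes free catalyst one to one, with the free catalyst charge, called the catalyst charge below, at 1.29 mM in each flask.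

Two rates then compete: the loss of substrate and the loss of impurity. If each is first order in its own species and in free catalyst, c(free catalyst) and the clock cancel from their ratio. The logarithmic fall of substrate is then a fixed multiple of the logarithmic fall of impurity, from c(impurity) to c(impurity) minus the catalyst charge. That multiple, ρ, is the selectivity factor of free catalyst for substrate over impurity.

The winter run gives 1.06 over 0.768, so 1.38. The midnight run gives 1.39. Their mean, read with the scatter of the readings, is 1.38.

My own reckoning leaves 60.3% substrate in eta. In beta, impurity is charged barely above the catalyst charge, 1.4 mM against 1.29 mM, so the same reckoning leaves 3.07% substrate. At 3.00 min the winter run reads more open intermediate than target, so my reckoning names open intermediate for beta.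

The forecast, holding that “the impurity seems to kill the free catalyst”, names open intermediate for beta at 63% (55% to 71%). For eta it names substrate at 60% (55% to 65%).

Beta ends with open intermediate at 63.8%, and eta with substrate at 60.9%.

    second catalyst + open intermediate ⇌ catalyst intermediate (K = 31.0 L mol⁻¹, k = 19.0 L mol⁻¹ s⁻¹)
    coupling partner + catalyst intermediate ⇌ second catalyst + target (K = 0.600, k = 110 L mol⁻¹ s⁻¹)
    free catalyst + impurity → spent catalyst (k = 140 L mol⁻¹ s⁻¹)
    substrate + free catalyst → free catalyst + open intermediate (k = 190 L mol⁻¹ s⁻¹)

In beta, free catalyst is down to 0.0272% of its charge at 6.00 min, and substrate still stands at 3.29% at 60.0 min. With ρ, the reckoned substrate was 3.07% against 3.30% in beta, and 60.3% against 60.9% in eta. At 1.56 mM of impurity, all else in beta held, ρ gives 8.89% substrate, and beta's substrate there has moved 6 points up from 3.30%.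

The readings come from a simulation with constants of no real substance; the scatter is artificial.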